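Each chain begun costs one initiator, and none of the steps thought possible gives one back, so chains begun cannot outnumber the initiator charged. That invariant gives the scale we use for this flask.

the same everywhere: free monomer 0.025 M

| flask | initiator | remark | time |
|---|---|---|---|
| cedar | 2.5 mol% | run made earlier |  |
| oak | 3.8 mol% | run made earlier |  |
| flask | 5 mol% |  | 10 d |

| run | time / d | monomer in chains / % | free monomer / % |
|---|---|---|---|
| cedar | 0.417 | 0 | 93 |
| cedar | 1.25 | 0 | 78 |
| cedar | 2.00 | 1 | 68 |
| cedar | 3.00 | 5 | 56 |
| cedar | 5.00 | 5 | 36 |
| cedar | 6.00 | 5 | 29 |
| oak | 0.500 | 0 | 93 |
| oak | 0.833 | 2 | 86 |
| oak | 1.25 | 1 | 81 |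
| oak | 2.00 | 0 | 69 |
| oak | 4.00 | 4 | 46 |
| oak | 6.00 | 8 | 28 |

(readings scatter by 1.5 percentage points)

- average number of monomer units in a chain (chains begun, living or dead) at 10 d
- part of the free monomer that has reacted at 10 d

- the average divides the monomer in chains by the number of chains begun, living and dead together
- steps thought possible: free monomer + living end -> monomer in chains + living end; free monomer + initiator -> living end + monomer in chains; initiator + monomer in chains -> spent initiator; free monomer -> uncatalysed product
- the earlier runs do not show the number of chains; that part of a forecast is a guess

Divide monomer in chains by initiator charged. For oak at 6.00 d this gives 2.11, and for cedar at 6.00 d it gives 2.00, both as readings with their scatter. This full-start average is what the average would be if every initiator had begun a chain. It is the zero of our scale, and the true average lies on it or above it.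

We build the flask up by hand. First comes the uncatalysed loss. Read as an exponential fall, free monomer gives a constant of 0.206 d⁻¹ in cedar and 0.212 d⁻¹ in oak, so we read the loss as little tied to initiator. Carried forward, cedar's constant gives our estimate of 12.7% left in the flask at 10 d, a conversion of 87.3%.

Next comes the initiator step, where each event puts one unit in a chain, so its average is 1. Growth on living ends then lifts the average. Taking monomer in chains in proportion to initiator charged and to monomer lost, we scale oak's full-start average to 2.55 for the flask. The last step, to spent initiator, has no column in the readings, and the number of chains has none either, so our figure is an estimate of the zero of the scale, not a bound on the flask.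

The forecast names 3 and 88%: “At most 5% can be chains begun, since each needs one initiator”.

The flask gives 10.8 and 90.2%.

    free monomer + living end → monomer in chains + living end, rate k1*[living end]*[free monomer] (k = 7.70 M⁻¹ h⁻¹)
    free monomer + initiator → living end + monomer in chains (k = 0.140 M⁻¹ h⁻¹)
    initiator + monomer in chains → spent initiator (k = 0.210 M⁻¹ h⁻¹)
    free monomer → uncatalysed product (k = 0.00760 h⁻¹)

In the flask at 10.0 d, monomer in chains of 15.4% makes the full-start average 3.08, so against 10.8 about 28.5% of the initiator charged began chains (the initiator efficiency). In a neighbour flask with 0.10 M of free monomer and the same loading, the full-start average is 11.4 against 24.5, a share of 46.5%. The flask has not come to rest. By 100 d free monomer goes from 9.81% to 0%, monomer in chains reaches 15.5% and the average slips to 10.2. Initiator falls from 63.6% to 9.68%, and spent initiator reaches 2.99%.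

The numbers in the tables were generated by integration from invented constants; noise was put on by code.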